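**Plan**

1. Retrosynthesis: cut the acyl C–O bond of the 2-methylbutanoate and the two O-benzyl bonds; cut the oxolane C2–C3 bond while the C3 arm carbon returns into the ring as a carbonyl carbon (4-diazooxan-3-one, Wolff retron); open the pyranone to a 2,4-disubstituted furan (Achmatowicz retron); cut the furan C4–CH2Ar bond (Negishi) and the carbinol C–aryl bond (Grignard).
2. Feature used: the oxolane O1–C2(aryl)–C3(CH2O arm)–C4(benzyl)–C5 is an oxan-3-one minus one ring carbon. Oxolane C2/C3/C4/C5 are pyranone C2/C4/C5/C6, the arm carbon is the pyranone carbonyl C3, and the trans aryl/benzyl pair is the 2,5-trans pair of the six-membered ring.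
3. Forward order of rings: furan (bought) → pyran-3-one by oxidative ring expansion → saturated 2,5-trans ketone enolate → 4-diazo ketone → oxolane by photochemical ring contraction; then ester reduction, acylation and debenzylation.
4. Stereochemistry: C2 from Sharpless kinetic resolution of the furyl carbinol, retained in the 1,2-shift. C4 from ligand-controlled CuH conjugate reduction of the 5-benzyl enone; the benzyl group is built into the furan because a C2 substituent alone would not steer a nucleophile arriving at C5. C3 from base equilibration of the ring-contracted ester. The side-chain centre is bought with (R)-2-methylbutanoic acid.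

Key step: step 8

Remarks before the steps:
- Ar = 4-(benzyloxy)-3-methoxyphenyl and ArCH2 = [4-(benzyloxy)-3-methoxyphenyl]methyl in all names below.
- Assumption 1: D-(−)-diisopropyl tartrate leaves the (S)-carbinol unreacted, in the sense established for 2-furylcarbinols (furyl outranks aryl in the CIP order, as it outranks alkyl).
- Assumption 2: (R)-DTBM-SEGPHOS is the ligand antipode whose copper hydride delivers hydrogen to C5 on the face cis to the C2 aryl group, by analogy with 3-alkylcyclohexenones; the antipode would be taken if a first run showed the opposite sense.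

**Route**

Step 1
Reactants: 1 4-bromofuran-2-carbaldehyde; 2 4-(benzyloxy)-3-methoxybenzyl chloride
Product: 4 4-(ArCH2)furan-2-carbaldehyde, via benzylic zinc chloride 3 (not isolated)
Conditions: 2, Zn dust, LiCl, THF, 25 °C; then 1, Pd(OAc)2 (2 mol %), SPhos (4 mol %), THF, 25–40 °C
Reagents that add atoms: none
Why: Negishi cross-coupling — LiCl-activated zinc inserts into the benzylic C–Cl bond and the benzylic zinc chloride couples with the bromofuran under palladium catalysis faster than it adds to the aldehyde, a group that organozinc halides tolerate.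

Step 2
Reactants: 4 4-(ArCH2)furan-2-carbaldehyde; 5 1-(benzyloxy)-4-bromo-2-methoxybenzene
Product: 7 rac-Ar[4-(ArCH2)furan-2-yl]methanol, via arylmagnesium bromide 6 (not isolated)
Conditions: 5, Mg, THF, 40 °C; then 4, THF, −20 → 0 °C; aq. NH4Cl
Reagents that add atoms: none
Why: Grignard addition of the aryl nucleophile to the only electrophilic group, the furan-2-carbaldehyde, gives the secondary furyl carbinol as the racemate.

Step 3
Reactants: 7 rac-Ar[4-(ArCH2)furan-2-yl]methanol
Product: 8 (S)-Ar[4-(ArCH2)furan-2-yl]methanol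
Conditions: Ti(OiPr)4 (0.2 equiv), D-(−)-diisopropyl tartrate (0.24 equiv), t-BuOOH (0.6 equiv), 4 Å MS, CH2Cl2, −20 °C; chromatographic separation from the pyranone
Reagents that add atoms: none
Why: Sharpless kinetic resolution of a 2-furylcarbinol — the titanium tartrate/hydroperoxide system oxidises the (R)-enantiomer to its pyranone much faster, so the (S)-carbinol, which carries the future C2 configuration, should be recovered at a little over half conversion.

Step 4
Reactants: 8 (S)-Ar[4-(ArCH2)furan-2-yl]methanol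
Product: 9 (2S)-2-Ar-5-(ArCH2)-6-hydroxy-2H-pyran-3(6H)-one (both C6 anomers)
Conditions: VO(acac)2 (5 mol %), t-BuOOH (1.3 equiv), CH2Cl2, 0 °C → rt
Reagents that add atoms: tert-butyl hydroperoxide, CC(C)(C)OO
Why: Achmatowicz rearrangement — hydroxyl-directed oxidation of the furan, opening to the ene-dione and closure of the carbinol oxygen onto the aldehyde give the six-membered lactol; the carbinol centre is not touched and becomes C2, and the furan C4 benzyl group ends on C5 of the enone.

Step 5
Reactants: 9 (2S)-2-Ar-5-(ArCH2)-6-hydroxy-2H-pyran-3(6H)-one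
Product: 10 (2S)-2-Ar-5-(ArCH2)-2H-pyran-3(6H)-one
Conditions: Et3SiH (3 equiv), CF3CO2H (5 equiv), CH2Cl2, −40 → −10 °C
Reagents that add atoms: none
Why: Ionic hydrogenation of the lactol — the acid ionises C6 to the conjugated oxocarbenium ion and the silane delivers hydride there; C2, next to the carbonyl, cannot ionise, and the cold, short exposure should keep its acidic C–H from enolising.

Step 6
Reactants: 10 (2S)-2-Ar-5-(ArCH2)-2H-pyran-3(6H)-one
Product: 13 (2S,5S)-2-Ar-5-(ArCH2)-4-(trifluoroacetyl)oxan-3-one (C4 unassigned; largely enolised), via bis(enoxy)diphenylsilane 11 (not isolated), via lithium enolate 12 (not isolated)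
Conditions: CuCl (3 mol %), NaOtBu (3 mol %), (R)-DTBM-SEGPHOS (3 mol %), Ph2SiH2 (0.55 equiv), toluene, −20 °C; then MeLi (1.15 equiv), THF, −20 → 0 °C; then CF3CO2CH2CF3 (1.3 equiv), −78 °C; aq. HCl
Reagents that add atoms: 2,2,2-trifluoroethyl trifluoroacetate, O=C(OCC(F)(F)F)C(F)(F)F
Why: Ligand-controlled copper hydride 1,4-reduction (asymmetric conjugate hydrosilylation of a β-substituted cyclic enone) sets C5 by reagent control, the C2 aryl group being too remote to bias the face, and the resulting C3–C4 silyl enol ether is turned by MeLi into the regio-defined lithium enolate, which is C-trifluoroacetylated at C4 (Claisen-type acylation) without the acidic C2–H ever meeting a strong base.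

Step 7
Reactants: 13 (2S,5S)-2-Ar-5-(ArCH2)-4-(trifluoroacetyl)oxan-3-one
Product: 14 (2S,5S)-2-Ar-5-(ArCH2)-4-diazooxan-3-one (2,5-trans)
Conditions: MsN3 (1.5 equiv), Et3N (1.5 equiv), H2O (1 equiv), MeCN, rt
Reagents that add atoms: methanesulfonyl azide, CS(=O)(=O)N=[N+]=[N-]
Why: Detrifluoroacetylative (Regitz-type deacylative) diazo transfer — the enolised 1,3-diketone attacks the sulfonyl azide and the adduct fragments with loss of the N-mesyl trifluoroacetamide, placing the diazo group on C4 under conditions expected to be too mild to epimerise C2.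

Step 8
Reactants: 14 (2S,5S)-2-Ar-5-(ArCH2)-4-diazooxan-3-one
Product: 17 methyl (2R,3R,4S)-2-Ar-4-(ArCH2)oxolane-3-carboxylate, via ketene 15 (not isolated), via ester epimer mixture 16 (not isolated)
Conditions: hν (365 nm), degassed MeOH, rt; then lamp off, NaOMe (0.3 equiv), MeOH, rt
Reagents that add atoms: methanol, CO
Why: Photochemical Wolff rearrangement of a cyclic 2-diazoketone: the ring holds the diazo and carbonyl groups s-cis, so excitation expels N2 in concert with the 1,2-shift of C2 from the carbonyl carbon C3 to the diazo carbon C4, and the former C3 leaves the ring as the ketene carbon that methanol captures as the methyl ester. The closest known reaction type is the six-to-five contraction of 2-diazocyclohexanones to cyclopentanecarboxylates. The oxolane therefore closes by ring contraction (the new bond is pyranone C2–C4, which is C2–C3 of the product), not by a cyclisation. C2 migrates with retention, so the 2,5-trans pair of 14 becomes the trans aryl/benzyl pair, while the new centre C3 arises on protonation of the enol ester, which is not expected to be selective, and is then set by NaOMe equilibration to the epimer with the ester trans to the directly attached aryl group and cis to the smaller CH2Ar group. The step needs migration to outrun hydrogen shift from C5 and O–H insertion of methanol; the enforced s-cis geometry favours the concerted path, and 365 nm light is absorbed by the diazoketone only, not by the benzyl ethers.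

Step 9
Reactants: 17 methyl (2R,3R,4S)-2-Ar-4-(ArCH2)oxolane-3-carboxylate
Product: 18 [(2R,3S,4S)-2-Ar-4-(ArCH2)oxolan-3-yl]methanol
Conditions: LiAlH4, THF, 0 °C; aqueous work-up
Reagents that add atoms: none
Why: Hydride reduction of the ester to the primary alcohol with LiAlH4 leaves the benzyl ethers and the oxolane alone and removes the last epimerisable centre (the descriptor at C3 changes by CIP priority only).

Step 10
Reactants: 18 [(2R,3S,4S)-2-Ar-4-(ArCH2)oxolan-3-yl]methanol; 19 (R)-2-methylbutanoic acid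
Product: 20 [(2R,3S,4S)-2-Ar-4-(ArCH2)oxolan-3-yl]methyl (2R)-2-methylbutanoate
Conditions: EDC·HCl (1.3 equiv), DMAP (0.1 equiv), CH2Cl2, 0 °C → rt
Reagents that add atoms: none
Why: Steglich esterification of the unhindered primary alcohol; the low temperature and small DMAP loading should keep the α-centre of the acid from racemising through a ketene.

Step 11
Reactants: 20 [(2R,3S,4S)-2-Ar-4-(ArCH2)oxolan-3-yl]methyl (2R)-2-methylbutanoate
Product: 21 [(2R,3S,4S)-2-(4-hydroxy-3-methoxyphenyl)-4-[(4-hydroxy-3-methoxyphenyl)methyl]oxolan-3-yl]methyl (2R)-2-methylbutanoate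
Conditions: H2 (1 atm), 10% Pd/C, EtOAc, rt
Reagents that add atoms: none
Why: Hydrogenolysis of the two aryl benzyl ethers in a neutral aprotic solvent, where phenolic benzyl ethers should be cleaved much faster than the cyclic benzylic C2–O bond; the ester is inert.

**Compound list**

1 | 4-bromofuran-2-carbaldehyde | O=Cc1cc(Br)co1 | starting material
2 | 4-(benzyloxy)-3-methoxybenzyl chloride | COc1cc(CCl)ccc1OCc1ccccc1 | starting material
3 | {[4-(benzyloxy)-3-methoxyphenyl]methyl}zinc chloride (formed in the flask) | COc1cc(C[Zn]Cl)ccc1OCc1ccccc1 | intermediate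
4 | 4-{[4-(benzyloxy)-3-methoxyphenyl]methyl}furan-2-carbaldehyde | O=Cc1cc(Cc2ccc(OCc3ccccc3)c(OC)c2)co1 | intermediate
5 | 1-(benzyloxy)-4-bromo-2-methoxybenzene | COc1cc(Br)ccc1OCc1ccccc1 | starting material
6 | [4-(benzyloxy)-3-methoxyphenyl]magnesium bromide (formed in the flask) | COc1cc([Mg]Br)ccc1OCc1ccccc1 | intermediate
7 | rac-[4-(benzyloxy)-3-methoxyphenyl](4-{[4-(benzyloxy)-3-methoxyphenyl]methyl}furan-2-yl)methanol | OC(c1cc(Cc2ccc(OCc3ccccc3)c(OC)c2)co1)c1ccc(OCc2ccccc2)c(OC)c1 | intermediate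
8 | (S)-[4-(benzyloxy)-3-methoxyphenyl](4-{[4-(benzyloxy)-3-methoxyphenyl]methyl}furan-2-yl)methanol | O[C@H](c1cc(Cc2ccc(OCc3ccccc3)c(OC)c2)co1)c1ccc(OCc2ccccc2)c(OC)c1 | intermediate
9 | (2S)-2-[4-(benzyloxy)-3-methoxyphenyl]-5-{[4-(benzyloxy)-3-methoxyphenyl]methyl}-6-hydroxy-2H-pyran-3(6H)-one, both C6 anomers | O=C1C=C(Cc2ccc(OCc3ccccc3)c(OC)c2)C(O)O[C@H]1c1ccc(OCc2ccccc2)c(OC)c1 | intermediate
10 | (2S)-2-[4-(benzyloxy)-3-methoxyphenyl]-5-{[4-(benzyloxy)-3-methoxyphenyl]methyl}-2H-pyran-3(6H)-one | O=C1C=C(Cc2ccc(OCc3ccccc3)c(OC)c2)CO[C@H]1c1ccc(OCc2ccccc2)c(OC)c1 | intermediate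
11 | bis{[(2S,5S)-2-Ar-5-(ArCH2)-5,6-dihydro-2H-pyran-3-yl]oxy}diphenylsilane (formed in the flask) | c1ccccc1[Si](c1ccccc1)(OC1=C[C@H](Cc2ccc(OCc3ccccc3)c(OC)c2)CO[C@H]1c1ccc(OCc2ccccc2)c(OC)c1)OC1=C[C@H](Cc2ccc(OCc3ccccc3)c(OC)c2)CO[C@H]1c1ccc(OCc2ccccc2)c(OC)c1 | intermediate
12 | lithium (2S,5S)-2-Ar-5-(ArCH2)-5,6-dihydro-2H-pyran-3-olate (formed in the flask) | [Li]OC1=C[C@H](Cc2ccc(OCc3ccccc3)c(OC)c2)CO[C@H]1c1ccc(OCc2ccccc2)c(OC)c1 | intermediate
13 | (2S,5S)-2-[4-(benzyloxy)-3-methoxyphenyl]-5-{[4-(benzyloxy)-3-methoxyphenyl]methyl}-4-(trifluoroacetyl)oxan-3-one, C4 unassigned | O=C1C(C(=O)C(F)(F)F)[C@H](Cc2ccc(OCc3ccccc3)c(OC)c2)CO[C@H]1c1ccc(OCc2ccccc2)c(OC)c1 | intermediate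
14 | (2S,5S)-2-[4-(benzyloxy)-3-methoxyphenyl]-5-{[4-(benzyloxy)-3-methoxyphenyl]methyl}-4-diazooxan-3-one (2,5-trans) | O=C1C(=[N+]=[N-])[C@H](Cc2ccc(OCc3ccccc3)c(OC)c2)CO[C@H]1c1ccc(OCc2ccccc2)c(OC)c1 | intermediate
15 | [2-Ar-4-(ArCH2)oxolan-3-ylidene]methanone, the 2,4-trans ketene with C2 and C4 as in 17 (formed in the flask) | O=C=C1[C@H](Cc2ccc(OCc3ccccc3)c(OC)c2)CO[C@H]1c1ccc(OCc2ccccc2)c(OC)c1 | intermediate
16 | methyl (2R,4S)-2-Ar-4-(ArCH2)oxolane-3-carboxylate, both C3 epimers (formed in the flask) | COC(=O)C1[C@H](Cc2ccc(OCc3ccccc3)c(OC)c2)CO[C@H]1c1ccc(OCc2ccccc2)c(OC)c1 | intermediate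
17 | methyl (2R,3R,4S)-2-[4-(benzyloxy)-3-methoxyphenyl]-4-{[4-(benzyloxy)-3-methoxyphenyl]methyl}oxolane-3-carboxylate (ester trans to aryl, cis to benzyl) | COC(=O)[C@@H]1[C@H](Cc2ccc(OCc3ccccc3)c(OC)c2)CO[C@H]1c1ccc(OCc2ccccc2)c(OC)c1 | intermediate
18 | [(2R,3S,4S)-2-[4-(benzyloxy)-3-methoxyphenyl]-4-{[4-(benzyloxy)-3-methoxyphenyl]methyl}oxolan-3-yl]methanol | OC[C@@H]1[C@H](Cc2ccc(OCc3ccccc3)c(OC)c2)CO[C@H]1c1ccc(OCc2ccccc2)c(OC)c1 | intermediate
19 | (R)-2-methylbutanoic acid | CC[C@@H](C)C(=O)O | starting material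
20 | [(2R,3S,4S)-2-[4-(benzyloxy)-3-methoxyphenyl]-4-{[4-(benzyloxy)-3-methoxyphenyl]methyl}oxolan-3-yl]methyl (2R)-2-methylbutanoate | CC[C@@H](C)C(=O)OC[C@@H]1[C@H](Cc2ccc(OCc3ccccc3)c(OC)c2)CO[C@H]1c1ccc(OCc2ccccc2)c(OC)c1 | intermediate
21 | [(2R,3S,4S)-2-(4-hydroxy-3-methoxyphenyl)-4-[(4-hydroxy-3-methoxyphenyl)methyl]oxolan-3-yl]methyl (2R)-2-methylbutanoate | CC[C@@H](C)C(=O)OC[C@@H]1[C@H](Cc2ccc(O)c(OC)c2)CO[C@H]1c1ccc(O)c(OC)c1 | target

**Count**

Total steps: 11. Longest linear sequence: 11 steps, from 1 (or 2) to 21; 5 and 19 enter in steps 2 and 10.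

**Steps most likely to fail, riskiest first**

Step 6. Facial selection by the chiral copper hydride may be eroded by the resident C2 centre, or the reduction may stall on the hindered β-benzyl enone. The silicon-to-lithium exchange may also be incomplete, or the enolate may be acylated on oxygen. The fallback sets out from 10 and comes back at 13; it relays configuration through neighbouring centres instead of using a chiral catalyst. Luche reduction (NaBH4, CeCl3·7H2O, MeOH, −78 °C) should give the 2,3-trans allylic alcohol F1. Mitsunobu inversion with 4-nitrobenzoic acid (PPh3, DIAD) gives the cis 4-nitrobenzoate F2, and methanolysis (K2CO3, MeOH) gives the cis allylic alcohol F3. Hydroxyl-directed hydrogenation with [Ir(cod)(PCy3)(py)]PF6 (H2, CH2Cl2) adds hydrogen on the face of the C3 hydroxyl, which is also the face of the C2 aryl group, and gives the saturated alcohol F4 with benzyl trans to aryl. Dess–Martin oxidation gives the ketone F5. Kinetic deprotonation at the C4 methylene with LiN(SiMe3)2 at −78 °C, followed by CF3CO2CH2CF3, gives 13.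

Step 8. Nitrogen loss may give a free carbene that undergoes hydrogen shift from C5 or O–H insertion of methanol instead of ring contraction, and the C3 equilibrium may be only weakly biased. The fallback sets out from 10 through the lithium enolate 12 made as in step 6, and comes back at 18; it runs the same 1,2-shift of C2 as a Meinwald (semipinacol) ring contraction. Trapping 12 with PhNTf2 gives the enol triflate F6. Reduction with Pd(OAc)2/PPh3, HCO2H and Bu3N gives the C3–C4 alkene F7. Epoxidation with dimethyldioxirane gives the 3,4-epoxide F8 (face not controlled). MgBr2·OEt2 opens the epoxide and contracts the ring to the oxolane-3-carbaldehyde F9; either sense of opening leads to the same constitution, and C2 and C5 are not touched. The aldehyde is equilibrated with DBU to the 2,3-trans epimer, and NaBH4 then gives 18.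

Step 3. The resolution may show a low rate difference between the enantiomers, because two aryl-type groups flank the carbinol, and it consumes half of 7 at best. The fallback sets out from 4 and comes back at 8; it is a catalytic asymmetric aryl transfer instead of a resolution. Commercial [4-(benzyloxy)-3-methoxyphenyl]boronic acid is transmetalated with Et2Zn to the aryl(ethyl)zinc F10. F10 adds to 4 in the presence of a chiral β-amino alcohol ligand such as 3-exo-morpholinoisoborneol, the antipode being chosen for the (S)-carbinol, to give 8 directly.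

**Further compounds**

F1 | step 6 | (2S,3R)-2-Ar-5-(ArCH2)-3,6-dihydro-2H-pyran-3-ol (2,3-trans) | O[C@@H]1C=C(Cc2ccc(OCc3ccccc3)c(OC)c2)CO[C@H]1c1ccc(OCc2ccccc2)c(OC)c1
F2 | step 6 | (2S,3S)-2-Ar-5-(ArCH2)-3,6-dihydro-2H-pyran-3-yl 4-nitrobenzoate (2,3-cis) | O=C(O[C@H]1C=C(Cc2ccc(OCc3ccccc3)c(OC)c2)CO[C@H]1c1ccc(OCc2ccccc2)c(OC)c1)c1ccc([N+](=O)[O-])cc1
F3 | step 6 | (2S,3S)-2-Ar-5-(ArCH2)-3,6-dihydro-2H-pyran-3-ol (2,3-cis) | O[C@H]1C=C(Cc2ccc(OCc3ccccc3)c(OC)c2)CO[C@H]1c1ccc(OCc2ccccc2)c(OC)c1
F4 | step 6 | (2S,3S,5S)-2-Ar-5-(ArCH2)oxan-3-ol | O[C@H]1C[C@H](Cc2ccc(OCc3ccccc3)c(OC)c2)CO[C@H]1c1ccc(OCc2ccccc2)c(OC)c1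
F5 | step 6 | (2S,5S)-2-Ar-5-(ArCH2)oxan-3-one (2,5-trans) | O=C1C[C@H](Cc2ccc(OCc3ccccc3)c(OC)c2)CO[C@H]1c1ccc(OCc2ccccc2)c(OC)c1
F6 | step 8 | (2S,5S)-2-Ar-5-(ArCH2)-5,6-dihydro-2H-pyran-3-yl trifluoromethanesulfonate | O=S(=O)(OC1=C[C@H](Cc2ccc(OCc3ccccc3)c(OC)c2)CO[C@H]1c1ccc(OCc2ccccc2)c(OC)c1)C(F)(F)F
F7 | step 8 | (2R,5S)-2-Ar-5-(ArCH2)-5,6-dihydro-2H-pyran (2,5-trans, C3=C4 alkene) | C1=C[C@H](Cc2ccc(OCc3ccccc3)c(OC)c2)CO[C@H]1c1ccc(OCc2ccccc2)c(OC)c1
F8 | step 8 | 2-Ar-5-(ArCH2)-3,7-dioxabicyclo[4.1.0]heptane, the 3,4-epoxide of F7 (epoxide face unassigned) | C12OC1[C@H](Cc3ccc(OCc4ccccc4)c(OC)c3)CO[C@H]2c1ccc(OCc2ccccc2)c(OC)c1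
F9 | step 8 | (2R,3R,4S)-2-Ar-4-(ArCH2)oxolane-3-carbaldehyde | O=C[C@@H]1[C@H](Cc2ccc(OCc3ccccc3)c(OC)c2)CO[C@H]1c1ccc(OCc2ccccc2)c(OC)c1
F10 | step 3 | [4-(benzyloxy)-3-methoxyphenyl](ethyl)zinc | CC[Zn]c1ccc(OCc2ccccc2)c(OC)c1
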